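## The problem

Verbenachalcone (15) is an unsymmetrical dimer of two dihydrochalcones. Rings B and B' are joined by a diaryl ether oxygen between C4 of ring B (OMe at C3) and C3' of ring B' (free OH at C4'), and each ring carries at C1 a CH2CH2C(=O) chain ending in a 2,4-dihydroxyphenyl ring A. There is no stereocentre, so the synthesis is a matter of regiochemistry and chemoselectivity only. Three things must be solved: a C–O bond between two electron-rich, ortho-oxygenated arenes; two aryl ketones with the acyl group ortho and para to the ring A oxygens; and the release of five phenols beside one methyl ether that must stay. Friedel–Crafts acylation of a resorcinol by the diacid is unattractive: 3-arylpropanoic acids with an activated ring (C6 of ring B is para to OMe) close to 1-indanones under the same Lewis acids, which also threaten the methyl ether. The free resorcinol ketones and the oxygen-rich ring B' are sensitive to oxidants and to base in air, so the phenols should be uncovered last and under neutral conditions. The enabling feature is the pattern of each ring A: acyl at C1, oxygen at C2 and C4. These carbons map onto C6, C1 and C3 of a 3-alkoxycyclohex-2-enone, whose C6 is a carbon nucleophile, so ring A can be carried two hydrogens short of aromatic, acylated as an enolate and aromatized afterwards.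

## Retrosynthesis

**15 from 14 (three O–benzyl bonds).** The last cut removes three benzyl ethers: one on the C4' oxygen of ring B' and one on the C4 oxygen of each ring A. Benzyl is chosen for all three because it is the only common group that leaves the C3 methyl ether untouched and falls in one neutral hydrogenolysis. Any Lewis-acid dealkylation would put the methyl ether at risk. Tribenzyl ether 14 is no simpler in skeleton but is robust and non-polar. The forward step only has to spare the chelated aryl ketones.

**14 from 12 (two rings A taken back by two hydrogens each).** Each 4-benzyloxy-2-hydroxyphenyl ketone is traced to a 6-acyl-3-(benzyloxy)cyclohex-2-enone, giving bis(β-diketone) 12. The alternative is to keep rings A aromatic and attach them by Friedel–Crafts or aryl-metal chemistry. Against that, this cut fixes the 1,2,4 pattern by construction, with no question of ortho/para acylation or of indanone closure. The forward reaction must remove two hydrogens from each ring without touching the two ArCH2CH2C(=O) units. Dihydrochalcones are themselves dehydrogenated by quinone oxidants, so the oxidation is directed to the carbon between the two carbonyls by selenenylation and selenoxide elimination, passing through bis-selenide 13.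

**12 from 6 and 9 (the two bonds between the ketone carbonyls and C1 of each ring A).** This is the strategic cut. It divides 12 into bis(N-methoxy-N-methylamide) 6 and two molecules of 3-(benzyloxy)cyclohex-2-en-1-one 9, which reacts as its kinetic lithium dienolate 10. Cutting the other side of the carbonyl (acyl anion or radical chemistry) would need rings A as activated aroyl partners. Cutting with an ester electrophile would let the β-diketone product quench the enolate. The amide forms chelated tetrahedral adduct 11, which holds the acyl group until work-up. The precursor is much simpler: 6 has no ring A at all, and 9 is a one-step compound. The forward step needs C6 deprotonation rather than C4, C-acylation rather than O-acylation, and completion at both amides.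

**6 from 5 (two amide C–N bonds).** Both amides come from the dimethyl ester 5 in one operation. The ester is kept through the diaryl ether synthesis because it tolerates carbonate base and copper, and because both phenolic building blocks are sold as methyl esters.

**5 from 3 and 4 (the diaryl ether C3'–O bond).** The ether is cut on the ring B' side. This gives aryl bromide 3 (ring B', phenol masked as benzyl ether) and phenol 4 (ring B, methyl dihydroferulate). This polarity is preferred because the halogen is easy to introduce ortho to the ring B' hydroxyl, whereas the ring B phenol is already in place in 4. A copper-catalysed Ullmann etherification is asked to join two ortho-substituted, electron-rich partners; this is the least comfortable of the ordinary steps.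

**3 from 1 by way of 2; 9 from 7 and 8.** Bromide 3 comes from methyl 3-(4-hydroxyphenyl)propanoate 1 by ortho-bromination to 2 and O-benzylation. Enone 9 comes from cyclohexane-1,3-dione 7 and benzyl alcohol 8 by acid-catalysed condensation. The alkoxy group of 9 becomes the C4 oxygen substituent of ring A, which is why it is benzyl.

## Roads not taken

**Alternative 1: ring B' built by pyrone Diels–Alder reaction.** The cut runs through ring B' (C1'–C2' and C3'–C4'). Forward, the 3-benzyloxy-2-pyrone-6-carboxylate A2 (a pyrone of the kind made by dehydrating a hexaric acid) is heated with the aryl ethynyl ether A3. Cycloaddition and loss of CO2 give benzoate A1 with the aryloxy group already on the new ring. The merit is real: the diaryl ether oxygen is installed before ring B' exists, so no metal-mediated coupling of two hindered, oxygenated arenes is needed, and the ynol ether polarization should give the right regiochemistry. On this point it is better than the chosen plan, whose Ullmann step is its weakest ordinary step. The weak points are more serious for this target. A1 carries only one-carbon handles (an ester and a masked aldehyde) where two C3 ketone chains with rings A are needed, so both must be redox-adjusted, extended and joined to rings A afterwards. The aryl ethynyl ether takes several steps and is thermally delicate. A benzene ring that can be bought is built de novo. Against the cleaner ether formation, the chosen plan offers a route of eight steps in which both chains are present from the first step.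

**Alternative 2: ring B built by keto ester–enal annulation.** The cut is through ring B (C1–C2 and C4–C5). Forward, the 4-aryloxyacetoacetate A6 and enal A5 are combined under secondary-amine catalysis (pyrrolidine with benzoic acid). Michael addition and intramolecular aldol condensation give cyclohexenone A4. The merits are a copper-free ether bond (made earlier by simple phenoxide alkylation) and mild organocatalytic conditions. The weaknesses: A4 still needs ester cleavage with decarboxylation, dehydrogenation and O-methylation before ring B is aromatic, so an aromatization is needed here as well, on a ring that is commercially available as a guaiacol. The annulation has to close through the aryloxy-bearing carbon and not through oxygen (hemiacetal or pyran formation). Rings A are still unattached at the end, so a twofold acylation like the one chosen would follow anyway. This road is longer, and it aromatizes ring B, where nothing is gained, in place of rings A, where the acylation pattern is fixed by the aromatization.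

**Alternative 3: twofold nickel-catalysed decarboxylative acylation.** The cut is on the other side of each carbonyl, between C=O and the α-CH2. Forward, diester 5 would be saponified and converted into the bis(N-hydroxyphthalimide) ester A8. NiCl2(dme), 4,4'-di-tert-butyl-2,2'-bipyridine and Zn powder would then couple both 2-arylethyl radicals with the 2-pyridyl thioester A9 to give pentabenzyl ether A7. One hydrogenolysis would finish. This is the strongest competitor. Rings A arrive aromatic with both oxygens in place, no dehydrogenation or peroxide step is needed, no strong base is used, and the step count from 5 is the same as in the chosen plan. In oxidation-state economy it is better. Its risks lie in the twofold radical coupling: each primary, unstabilized radical can be reduced, dimerize or couple only once. The ortho-benzyloxy, electron-rich aroyl thioester is a slow acyl partner. The thioester takes about three steps against one for 9. Against the better redox economy, the chosen plan relies on a two-electron enolate acylation that can be driven to completion at both sites by an excess of a cheap nucleophile, and the ortho oxygen of ring A (the enone carbonyl) assists the bond formation by chelation.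

Key step: step 6

## Route

Remark on the chemistry: 11, 12 and 13 carry stereocentres at the acylated ring carbons (11 also at the hemiaminal carbons). They are destroyed on aromatization, so these compounds are drawn without configuration and carried as mixtures of diastereomers and tautomers.

Step 1
Reactants: 1 methyl 3-(4-hydroxyphenyl)propanoate
Product: 2 methyl 3-(3-bromo-4-hydroxyphenyl)propanoate
Conditions: N-bromosuccinimide (1.0 equiv), MeCN, 0 °C → rt
Reagents that add atoms: N-bromosuccinimide, O=C1CCC(=O)N1Br
Why: Electrophilic aromatic bromination of a para-substituted phenol; the hydroxyl directs to the two equivalent ortho positions, and one equivalent of reagent at low temperature should stop at the monobromide.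

Step 2
Reactants: 2 methyl 3-(3-bromo-4-hydroxyphenyl)propanoate
Product: 3 methyl 3-[4-(benzyloxy)-3-bromophenyl]propanoate
Conditions: BnBr, K2CO3, acetone, reflux
Reagents that add atoms: benzyl bromide, BrCc1ccccc1
Why: Williamson ether synthesis (phenoxide SN2 on benzyl bromide); carbonate leaves the methyl ester alone. The benzyl ether prevents self-coupling in step 3 and is removed at the end together with the other two.

Step 3
Reactants: 3 methyl 3-[4-(benzyloxy)-3-bromophenyl]propanoate; 4 methyl 3-(4-hydroxy-3-methoxyphenyl)propanoate
Product: 5 methyl 3-[4-[2-(benzyloxy)-5-(3-methoxy-3-oxopropyl)phenoxy]-3-methoxyphenyl]propanoate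
Conditions: CuI (20 mol %), N,N-dimethylglycine·HCl (60 mol %), Cs2CO3, 1,4-dioxane, 100 °C, Ar
Reagents that add atoms: none
Why: Ullmann diaryl ether synthesis catalysed by CuI with an amino acid ligand, the established protocol for aryl bromides and ortho-substituted phenols near 100 °C. Anhydrous carbonate should leave both methyl esters intact, and an excess of phenol 4 compensates for the electron-rich bromide.

Step 4
Reactants: 5 methyl 3-[4-[2-(benzyloxy)-5-(3-methoxy-3-oxopropyl)phenoxy]-3-methoxyphenyl]propanoate
Product: 6 3-[4-[2-(benzyloxy)-5-[3-[methoxy(methyl)amino]-3-oxopropyl]phenoxy]-3-methoxyphenyl]-N-methoxy-N-methylpropanamide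
Conditions: MeNH(OMe)·HCl, i-PrMgCl, THF, −20 → 0 °C
Reagents that add atoms: N,O-dimethylhydroxylamine hydrochloride, CNOC.Cl
Why: Direct ester-to-Weinreb-amide aminolysis by the chloromagnesium amide made in the flask from the hydrochloride and i-PrMgCl. The magnesium-chelated adduct prevents further addition, and aryl ethers are inert.

Step 5
Reactants: 7 cyclohexane-1,3-dione; 8 benzyl alcohol
Product: 9 3-(benzyloxy)cyclohex-2-en-1-one
Conditions: TsOH·H2O (cat.), toluene, reflux, Dean–Stark
Reagents that add atoms: none
Why: Acid-catalysed condensation of the enolized 1,3-dione with the alcohol under azeotropic removal of water gives the vinylogous ester; the symmetry of 7 allows only one product.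

Step 6
Reactants: 6 3-[4-[2-(benzyloxy)-5-[3-[methoxy(methyl)amino]-3-oxopropyl]phenoxy]-3-methoxyphenyl]-N-methoxy-N-methylpropanamide; 9 3-(benzyloxy)cyclohex-2-en-1-one
Product: 12 3-(benzyloxy)-6-[3-[4-[2-(benzyloxy)-5-[3-[4-(benzyloxy)-2-oxocyclohex-3-en-1-yl]-3-oxopropyl]phenoxy]-3-methoxyphenyl]propanoyl]cyclohex-2-en-1-one (bis-β-diketone; epimers and enol tautomers), via lithium dienolate 10 (not isolated), via dilithium tetrahedral bis-adduct 11 (not isolated)
Conditions: 9 (5 equiv), LiN(i-Pr)2 (4.8 equiv), THF, −78 °C; then 6, −78 → −20 °C; sat. aq. NH4Cl
Reagents that add atoms: lithium diisopropylamide, [Li]N(C(C)C)C(C)C (supplies only the lithium of 10 and 11; no atom of it stays in 12)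
Why: LiN(i-Pr)2 removes a C6 proton of 9 under kinetic control to give the cross-conjugated dienolate 10; the C4 protons are removed more slowly and the benzylic OCH2 protons are far less acidic. C6 of 10 adds to each amide carbonyl of 6 to give the N-methoxy-chelated tetrahedral lithium adduct 11, which does not release a ketone in the flask and so cannot be attacked a second time. Mild aqueous work-up collapses 11 to the β-diketone 12, expected largely as its hydrogen-bonded enol. The closest known reaction type is the Stork–Danheiser α'-functionalization of 3-alkoxycyclohexenone enolates, combined with the acylation of lithium ketone enolates by N-methoxy-N-methylamides. No ring is closed; two carbon–carbon bonds are formed. The two new stereocentres at the acylated ring carbons are not controlled and need not be, since they are enolizable and disappear on aromatization. C- over O-acylation is secured by the lithium counter-ion in THF and the amide electrophile, and site selectivity by deprotonation at −78 °C. Complete twofold conversion is secured by more than two equivalents of 10 per amide, with the base kept slightly short of 9 so that no free amide base attacks 6.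

Step 7
Reactants: 12 3-(benzyloxy)-6-[3-[4-[2-(benzyloxy)-5-[3-[4-(benzyloxy)-2-oxocyclohex-3-en-1-yl]-3-oxopropyl]phenoxy]-3-methoxyphenyl]propanoyl]cyclohex-2-en-1-one
Product: 14 1-[4-(benzyloxy)-2-hydroxyphenyl]-3-[4-[2-(benzyloxy)-5-[3-[4-(benzyloxy)-2-hydroxyphenyl]-3-oxopropyl]phenoxy]-3-methoxyphenyl]propan-1-one, via bis-selenide 13 (not isolated)
Conditions: PhSeCl (2.2 equiv), pyridine, CH2Cl2, 0 °C; then 30% aq. H2O2, 0 °C → rt
Reagents that add atoms: phenylselenenyl chloride, Cl[Se]c1ccccc1 (its PhSe groups stand in 13 only and leave in the elimination; no atom of it stays in 14)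
Why: α-Selenenylation of the enolized β-diketone at the carbon between the two carbonyls, then oxidation to the selenoxide, whose syn-elimination can only take a hydrogen from the neighbouring ring CH2. The resulting cyclohexa-2,5-dienone tautomerizes at once to the chelated 2-hydroxyaryl ketone. The oxidation is confined to the two ring carbons, so the ArCH2CH2C(=O) units and the benzyl ethers should be untouched.

Step 8
Reactants: 14 1-[4-(benzyloxy)-2-hydroxyphenyl]-3-[4-[2-(benzyloxy)-5-[3-[4-(benzyloxy)-2-hydroxyphenyl]-3-oxopropyl]phenoxy]-3-methoxyphenyl]propan-1-one
Product: 15 verbenachalcone, 1-(2,4-dihydroxyphenyl)-3-[4-[5-[3-(2,4-dihydroxyphenyl)-3-oxopropyl]-2-hydroxyphenoxy]-3-methoxyphenyl]propan-1-one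
Conditions: H2 (1 atm), 10% Pd/C, EtOAc–MeOH, rt
Reagents that add atoms: none
Why: Catalytic hydrogenolysis of three aryl benzyl ethers over Pd/C; the diaryl ether, the methyl ether and the electron-rich, hydrogen-bonded aryl ketones are expected to be inert at 1 atm and room temperature.

## Compound list

1 | methyl 3-(4-hydroxyphenyl)propanoate | COC(=O)CCc1ccc(O)cc1 | starting material
2 | methyl 3-(3-bromo-4-hydroxyphenyl)propanoate | COC(=O)CCc1ccc(O)c(Br)c1 | intermediate
3 | methyl 3-[4-(benzyloxy)-3-bromophenyl]propanoate | COC(=O)CCc1ccc(OCc2ccccc2)c(Br)c1 | intermediate
4 | methyl 3-(4-hydroxy-3-methoxyphenyl)propanoate | COC(=O)CCc1ccc(O)c(OC)c1 | starting material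
5 | methyl 3-[4-[2-(benzyloxy)-5-(3-methoxy-3-oxopropyl)phenoxy]-3-methoxyphenyl]propanoate | COC(=O)CCc1ccc(Oc2cc(CCC(=O)OC)ccc2OCc2ccccc2)c(OC)c1 | intermediate
6 | 3-[4-[2-(benzyloxy)-5-[3-[methoxy(methyl)amino]-3-oxopropyl]phenoxy]-3-methoxyphenyl]-N-methoxy-N-methylpropanamide | CON(C)C(=O)CCc1ccc(Oc2cc(CCC(=O)N(C)OC)ccc2OCc2ccccc2)c(OC)c1 | intermediate
7 | cyclohexane-1,3-dione | O=C1CCCC(=O)C1 | starting material
8 | benzyl alcohol | OCc1ccccc1 | starting material
9 | 3-(benzyloxy)cyclohex-2-en-1-one | O=C1CCCC(OCc2ccccc2)=C1 | intermediate
10 | lithium 5-(benzyloxy)cyclohexa-1,5-dien-1-olate (kinetic dienolate of 9, formed in the flask) | [Li+].[O-]C1=CCCC(OCc2ccccc2)=C1 | intermediate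
11 | dilithium tetrahedral bis-adduct: each former amide carbon of 6 bears O–Li, N(OMe)Me and C6 of a 3-(benzyloxy)cyclohex-2-enone ring (formed in the flask, mixture of diastereomers) | COc1cc(CCC([O-])(N(C)OC)C2CCC(OCc3ccccc3)=CC2=O)ccc1Oc1cc(CCC([O-])(N(C)OC)C2CCC(OCc3ccccc3)=CC2=O)ccc1OCc1ccccc1.[Li+].[Li+] | intermediate
12 | 3-(benzyloxy)-6-[3-[4-[2-(benzyloxy)-5-[3-[4-(benzyloxy)-2-oxocyclohex-3-en-1-yl]-3-oxopropyl]phenoxy]-3-methoxyphenyl]propanoyl]cyclohex-2-en-1-one (epimers and enol tautomers) | COc1cc(CCC(=O)C2CCC(OCc3ccccc3)=CC2=O)ccc1Oc1cc(CCC(=O)C2CCC(OCc3ccccc3)=CC2=O)ccc1OCc1ccccc1 | intermediate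
13 | bis-selenide: 12 with a phenylselanyl group on each acylated ring carbon (formed in the flask, mixture of diastereomers) | COc1cc(CCC(=O)C2([Se]c3ccccc3)CCC(OCc3ccccc3)=CC2=O)ccc1Oc1cc(CCC(=O)C2([Se]c3ccccc3)CCC(OCc3ccccc3)=CC2=O)ccc1OCc1ccccc1 | intermediate
14 | 1-[4-(benzyloxy)-2-hydroxyphenyl]-3-[4-[2-(benzyloxy)-5-[3-[4-(benzyloxy)-2-hydroxyphenyl]-3-oxopropyl]phenoxy]-3-methoxyphenyl]propan-1-one (tri-O-benzylverbenachalcone) | COc1cc(CCC(=O)c2ccc(OCc3ccccc3)cc2O)ccc1Oc1cc(CCC(=O)c2ccc(OCc3ccccc3)cc2O)ccc1OCc1ccccc1 | intermediate
15 | verbenachalcone, 1-(2,4-dihydroxyphenyl)-3-[4-[5-[3-(2,4-dihydroxyphenyl)-3-oxopropyl]-2-hydroxyphenoxy]-3-methoxyphenyl]propan-1-one | COc1cc(CCC(=O)c2ccc(O)cc2O)ccc1Oc1cc(CCC(=O)c2ccc(O)cc2O)ccc1O | target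

## Step count and risks

Total: 8 steps. Longest linear sequence: 7 steps (steps 1, 2, 3, 4, 6, 7, 8 from 1); step 5 is a one-step side branch.

**Step 6 (key step).** The most likely failure is incomplete twofold acylation. Proton transfer from the amide α-CH2 groups, or from diketone released too early, could quench the dienolate and leave mono-acylated material. Attack of residual amide base on the N-methoxy group could degrade 6. The fallback replaces acylation by aldol addition and oxidation. It sets out from 6, which is reduced with i-Bu2AlH (THF, −78 °C) to 3-[4-[2-(benzyloxy)-5-(3-oxopropyl)phenoxy]-3-methoxyphenyl]propanal F1. Dienolate 10 (from 9 and LiN(i-Pr)2) adds to both aldehydes at −78 °C to give the bis(β-hydroxy ketone) F2. Dess–Martin periodinane oxidizes both carbinols, and the sequence returns to the route at 12. Aldehydes are far better electrophiles than amides, and no acidic product forms during the carbon–carbon bond formation.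

**Step 7.** Two processes could interfere. Selenenylation could compete at the α-carbon of the vinylogous ester. The seleninic acid by-product with excess peroxide could over-oxidize the new electron-rich hydroxyaryl ketone (Baeyer–Villiger or Dakin-type oxygen insertion). The fallback uses halogenation and dehydrohalogenation, with no peroxide. It sets out from 12, which is brominated at the carbon between the carbonyls with N-bromosuccinimide (CH2Cl2, 0 °C) to give the bis(α-bromo diketone) F3. Elimination of HBr with DBU gives the dienone, which tautomerizes, and the sequence returns at 14.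

**Step 3.** Coupling of an ortho-alkoxy aryl bromide with an ortho-methoxy phenol may be slow. Prolonged heating with carbonate invites protodebromination and partial ester hydrolysis. The fallback reverses the roles at copper by an oxidative Chan–Lam etherification at room temperature. It sets out from 3, which is borylated (B2pin2, Pd(dppf)Cl2, KOAc, dioxane, 80 °C) to methyl 3-[4-(benzyloxy)-3-(4,4,5,5-tetramethyl-1,3,2-dioxaborolan-2-yl)phenyl]propanoate F4. Cleavage with NaIO4/NH4OAc in aqueous acetone gives [2-(benzyloxy)-5-(3-methoxy-3-oxopropyl)phenyl]boronic acid F5. Coupling with phenol 4 (Cu(OAc)2, pyridine, 4 Å molecular sieves, CH2Cl2, air, rt) returns to the route at 5.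

**Step 8.** Hydrogenolysis could stall if traces of selenium from step 7 poison the palladium surface. Forcing the reaction could then reduce the benzylic ketones. The fallback is a Lewis-acid debenzylation: from 14, BCl3 with pentamethylbenzene as cation scavenger (CH2Cl2, −78 °C) cleaves the three benzyl ethers, and the aryl methyl ether should survive at that temperature. It arrives directly at 15 and makes no new intermediate.

## Further compounds

F1 | step 6 | 3-[4-[2-(benzyloxy)-5-(3-oxopropyl)phenoxy]-3-methoxyphenyl]propanal | COc1cc(CCC=O)ccc1Oc1cc(CCC=O)ccc1OCc1ccccc1
F2 | step 6 | bis(β-hydroxy ketone): 12 with both side-chain ketones as secondary alcohols (mixture of diastereomers) | COc1cc(CCC(O)C2CCC(OCc3ccccc3)=CC2=O)ccc1Oc1cc(CCC(O)C2CCC(OCc3ccccc3)=CC2=O)ccc1OCc1ccccc1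
F3 | step 7 | bis(α-bromo diketone): 12 with bromine on each acylated ring carbon (mixture of diastereomers) | COc1cc(CCC(=O)C2(Br)CCC(OCc3ccccc3)=CC2=O)ccc1Oc1cc(CCC(=O)C2(Br)CCC(OCc3ccccc3)=CC2=O)ccc1OCc1ccccc1
F4 | step 3 | methyl 3-[4-(benzyloxy)-3-(4,4,5,5-tetramethyl-1,3,2-dioxaborolan-2-yl)phenyl]propanoate | COC(=O)CCc1ccc(OCc2ccccc2)c(B2OC(C)(C)C(C)(C)O2)c1
F5 | step 3 | [2-(benzyloxy)-5-(3-methoxy-3-oxopropyl)phenyl]boronic acid | COC(=O)CCc1ccc(OCc2ccccc2)c(B(O)O)c1
F0 | step 8 | none | none
A1 | alternative 1 | methyl 4-(benzyloxy)-3-[4-(1,3-dioxolan-2-yl)-2-methoxyphenoxy]benzoate | COC(=O)c1ccc(OCc2ccccc2)c(Oc2ccc(C3OCCO3)cc2OC)c1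
A2 | alternative 1 | methyl 3-(benzyloxy)-2-oxo-2H-pyran-6-carboxylate | COC(=O)C1=CC=C(OCc2ccccc2)C(=O)O1
A3 | alternative 1 | 2-[4-(ethynyloxy)-3-methoxyphenyl]-1,3-dioxolane | C#COc1ccc(C2OCCO2)cc1OC
A4 | alternative 2 | tert-butyl 3-[2-(benzyloxy)-5-(3-methoxy-3-oxopropyl)phenoxy]-6-(3-methoxy-3-oxopropyl)-2-oxocyclohex-3-ene-1-carboxylate (mixture of epimers) | CC(C)(C)OC(=O)C1C(CCC(=O)OC)CC=C(Oc2cc(CCC(=O)OC)ccc2OCc2ccccc2)C1=O
A5 | alternative 2 | methyl (E)-6-oxohex-4-enoate | COC(=O)CC/C=C/C=O
A6 | alternative 2 | tert-butyl 4-[2-(benzyloxy)-5-(3-methoxy-3-oxopropyl)phenoxy]-3-oxobutanoate | CC(C)(C)OC(=O)CC(=O)COc1cc(CCC(=O)OC)ccc1OCc1ccccc1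
A7 | alternative 3 | pentabenzyl verbenachalcone | COc1cc(CCC(=O)c2ccc(OCc3ccccc3)cc2OCc2ccccc2)ccc1Oc1cc(CCC(=O)c2ccc(OCc3ccccc3)cc2OCc2ccccc2)ccc1OCc1ccccc1
A8 | alternative 3 | bis(1,3-dioxoisoindolin-2-yl) ester of the diacid corresponding to 5 | O=C(CCc1ccc(Oc2cc(CCC(=O)ON3C(=O)c4ccccc4C3=O)ccc2OCc2ccccc2)c(OC)c1)ON1C(=O)c2ccccc2C1=O
A9 | alternative 3 | S-(pyridin-2-yl) 2,4-bis(benzyloxy)benzenecarbothioate | O=C(Sc1ccccn1)c1ccc(OCc2ccccc2)cc1OCc1ccccc1
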